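## The problem

The target is a daucane ester: a trans-fused bicyclo[5.3.0]decane in which the seven-membered ring A (C1, C5–C10) and the five-membered ring B (C1–C5) share the C1–C5 bond. C1 is quaternary (methyl) and C5 is a methine. There are five stereocentres: C1, C4 (tertiary carbinol with isopropyl), C5, C6 (veratrate) and C10 (angelate, allylic to the C8=C9 alkene that carries the C8 methyl). The absolute configuration is (1S,4R,5S,6S,10R).

C1 is the only centre that later steps cannot correct. Its methyl is axial to both rings and can steer the others:
- syn addition to a C5=C6 alkene opposite to the methyl gives 5α-H and 6α-O;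
- a nucleophile adds to a C4 ketone opposite to the methyl and gives the 4β-carbinol;
- hydride adds to a C10 ketone opposite to the methyl as well, which gives the 10β-alcohol, whereas the target has the 10α-ester. C10 therefore needs an inversion.

Fragile groups are the angelate (Z-enoate, isomerised to the tiglate by nucleophiles, base or heat) on an ionisable allylic carbon, the tertiary C4 alcohol, and any C6 acyloxy group while C4 is a ketone (β-elimination). The esters should go on late and under near-neutral conditions.

The feature that opens the structure: C1 lies between C5 and C10, which are the two carbonyl carbons of a 2-methylcycloheptane-1,3-dione, and C4 ends a three-carbon chain on C1. An aldehyde at C4 can add to C5 as an acyl anion. Because the two ring carbonyls are enantiotopic, one catalytic event closes ring B and fixes C1.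

## Retrosynthesis

**C10–O (21 ⇒ 19 + 20).** The angelate C–O bond is cut with inversion: target 21 comes from the 10β-allylic alcohol 19 and angelic acid 20 by a Mitsunobu reaction. Cutting the acyl–oxygen bond instead would need the 10α-alcohol, which requires a reduction against the methyl bias. The forward step must invert a neopentylic allylic carbinol and keep the Z-enoate.

**Ring A unsaturation and C8 methyl (19 ⇒ 18 ⇒ 17 ⇒ 16 ⇒ 15).** The allylic alcohol 19 is the 1,2-reduction product of enone 18. The C8–CH3 bond and the C8=C9 alkene are traced to the saturated C10 ketone 15 by two dehydrogenations (16, 18) around one cuprate addition (17). Only C9 can enolise, because C1 is quaternary, so regiochemistry is not in question. This removes an alkene, a methyl group and a stereocentre.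

**C4–isopropyl (15 ⇒ 14).** The C4–CH(CH3)2 bond is cut to diketone 14. An organocerium reagent must choose the C4 cyclopentanone over the C10 ketone (flanked by quaternary C1) and must add from the α face, opposite to the methyl.

**C6 ester and oxidation levels (14 ⇒ 13 ⇒ 12 ⇒ 10 + 11).** Both ketones of 14 are reached by oxidation of diol 13, freed from bis-silyl ether 12. The ester bond of 12 is cut to alcohol 10 and veratric acid 11. Putting the veratrate on here means the C6 hydroxyl needs no protecting group of its own.

**C5–H and C6–O (10 ⇒ 8).** Both bonds are cut together, as hydroboration–oxidation of the C5=C6 alkene of 8. Syn addition couples the two centres, so one facial choice gives the trans ring fusion and the 6α-oxygen. An enone cannot be hydroborated, which is why C4 and C10 pass through the alcohol level.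

**Protection and reduction (8 ⇒ 7 ⇒ 6).** Bis-silyl ether 8 comes from diol 7, made by oxazaborolidine-controlled reduction of enedione 6. The catalyst places both hydroxyls on the methyl face, where the C4 silyl ether shields the β face of the alkene and the C10 silyl ether lies equatorial and clear of the α face.

**C5–OH (6 ⇒ 5).** The alkene of 6 comes from dehydration of the tertiary ketol 5. C5 has hydrogen on only one neighbour (C6), so only one alkene can form, and the ring-fusion configuration of 5 does not matter.

**C4–C5, the key cut (5 ⇒ 4).** Cutting C4–C5 of ketol 5 opens ring B and gives the achiral keto aldehyde 4. All stereochemistry is removed. The forward reaction, a carbene-catalysed crossed benzoin addition, must distinguish two enantiotopic ketones.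

**C1–C2 and C1–CH3 (4 ⇒ 2 + 3, 2 ⇒ 1).** Aldehyde 4 is the Michael adduct of 2-methylcycloheptane-1,3-dione 2 and acrolein 3. Dione 2 is the C-methylation product of cycloheptane-1,3-dione 1.

## Roads not taken

**Alternative 1:** The cut is C1–C5, made by an Ireland–Claisen rearrangement that contracts a larger ring. An ester oxygen tying the C4 carboxyl carbon to C9 is released as C1–C5 forms. The product is cycloheptene acid A1 (C4 carboxyl on C5, vinyl C2=C3 on C1, C9=C10 alkene, C8 methyl, silylated C6 oxygen).
- Merits: one pericyclic step sets the vicinal C1/C5 pair through a cyclic transition state, and ring A arrives with the C6 oxygen and the C8 methyl in place. The C10 oxygen could later be delivered as an electrophile to the C9=C10 alkene from the face opposite to the methyl, which is the face the target needs. On that point it is better than the chosen plan, which must invert C10.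
- Weak points: the rearrangement substrate must already hold three stereocentres and a trisubstituted alkene of defined geometry, so it needs a long linear synthesis. C1 depends on a boat-versus-chair preference of a medium-ring ketene acetal that is not secured. Ring B still has to be closed between C3 and C4, and the alkene has to be moved to C8=C9.
- Comparison: the chosen plan sets a two-step achiral precursor and catalytic asymmetric induction against the better C10 logic of A1.

**Alternative 2:** The cut is C1–C10, made by a divinylcyclopropane Cope rearrangement. The C6–C8 bond of a three-membered ring breaks while C1–C10 forms. The product is bicyclic diene A2 (10-OPMB, C5=C6 and C8=C9 alkenes, C4 dioxolane).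
- Merits: A2 is the most advanced of the four key-step products. Ring A arrives with the C8=C9 alkene and its methyl, with C5=C6 ready for hydroboration, and with C10 translated stereospecifically from enol-ether geometry. No inversion at C10 is needed, a clear advantage over the chosen plan.
- Weak points: the rearrangement must create quaternary C1 from a tetrasubstituted cyclopentene terminus folded over the three-membered ring, the classic retarded case. The cis-cyclopropane must be made as one enantiomer with an E-enol ether. A2 also carries two trisubstituted alkenes that a hydroboration at C5=C6 would have to tell apart.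
- Comparison: the chosen plan offers a key bond formed by a simple 5-exo carbonyl addition and later alkene chemistry that never meets a second alkene. It pays with more redox steps.

**Alternative 3:** The cuts are C1–C5 and C8–C9, made together by an intramolecular (4+3) cycloaddition. An oxyallyl cation spanning C9–C10(O)–C1 adds across the termini of a tethered E,E-diene. The product is hydroazulenone A3 (C10 ketone, C6=C7 alkene, C8 methyl, silylated C4 carbinol with its isopropyl group).
- Merits: both rings and two bonds form in one step. The C4 carbinol and the C8 methyl are present from the start, so no organometallic addition next to an ester is needed. It would be the shortest route, and here it beats the chosen plan.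
- Weak points: C4 is the only stereocentre before the cycloaddition and must control C1, C5 and C8 through a three-atom tether, with endo/exo and ring-fusion selectivity both open. The alkene ends at C6=C7, so the 6α-oxygen needs a hydration with no inherent bias between C6 and C7. The C10 problem is the same as in the chosen plan. The tertiary carbinol must first be made enantiopure.
- Comparison: against that brevity the chosen plan assigns each stereocentre to one identified control element.

Key step: step 3

Remark on naming: locants C1–C10 are those of the target core (ring A = C1, C5–C10; ring B = C1–C5). β is the face of the C1 methyl and α the opposite face.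

Remark on step 3: the sense of induction is not assigned in advance. Either antipode of the salt can be made from the corresponding 1-amino-2-indanol, and whichever delivers the drawn enantiomer of 5 is used.

## Route

Step 1
Reactants: 1 cycloheptane-1,3-dione
Product: 2 2-methylcycloheptane-1,3-dione
Conditions: MeI, K2CO3, acetone, reflux; dilute HCl work-up
Reagents that add atoms: iodomethane, CI
Why: C-alkylation of the stabilised 1,3-diketone enolate at the doubly activated carbon; the minor O-methyl enol ether is hydrolysed back to 1 by the acidic work-up and recycled.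

Step 2
Reactants: 2 2-methylcycloheptane-1,3-dione; 3 acrolein
Product: 4 3-(1-methyl-2,7-dioxocycloheptyl)propanal (achiral keto aldehyde; CHO = C4)
Conditions: Et3N (0.1 equiv), MeCN, 0 → 23 °C
Reagents that add atoms: none
Why: Amine-catalysed Michael addition of the diketone enolate to acrolein creates quaternary C1 in a mirror-symmetric product; C1 carries no hydrogen, so the adduct cannot revert by enolisation at that carbon.

Step 3
Reactants: 4 3-(1-methyl-2,7-dioxocycloheptyl)propanal
Product: 5 (3aR,8aS)-3a-hydroxy-8a-methyloctahydroazulene-3,8-dione (cis-fused ketol: C4 ketone; 5β-hydroxyl; C10 ketone; C1 S)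
Conditions: cis-2-(pentafluorophenyl)-5a,10b-dihydro-4H,6H-indeno[2,1-b][1,2,4]triazolo[4,3-d][1,4]oxazin-2-ium tetrafluoroborate (10 mol %; the enantiomer that gives the drawn configuration), DBU (10 mol %), CH2Cl2 (0.02 M), 23 °C
Reagents that add atoms: none
Why: The carbene freed from the triazolium salt adds to the aldehyde carbon C4 and a proton shift gives the Breslow intermediate, whose nucleophilic C4 attacks one ring carbonyl; collapse of the adduct releases the carbene and leaves the C4 ketone and the C5 tertiary alcohol. The closest known reaction type is the carbene-catalysed desymmetrising intramolecular crossed benzoin reaction of 2,2-disubstituted cyclohexane-1,3-diones with the same 3-oxopropyl chain, of which 4 is the ring-enlarged homologue. Ring B closes in the 5-exo-trig mode. C1 is set by the choice between the enantiotopic C5 and C10 carbonyls, made by the aminoindanol backbone and N-aryl group of the catalyst, which leave one face of the enaminol open. C5 follows from C1, because the three-atom tether reaches the carbonyl only in the geometry that gives the cis-fused ketol. Only the aldehyde can form a Breslow intermediate, and no aldol path competes (C1 is quaternary and closure from C3 would give a four-membered ring), so the ketones act only as acceptors; dilution suppresses aldehyde dimerisation.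

Step 4
Reactants: 5 cis-fused ketol
Product: 6 (8aS)-8a-methyl-1,2,5,6,7,8a-hexahydroazulene-3,8-dione (Δ5-en-4-one with free C10 ketone)
Conditions: SOCl2, pyridine, CH2Cl2, −20 → 0 °C
Reagents that add atoms: none
Why: Dehydration of a tertiary α-ketol through its chlorosulfite by base-assisted E2 elimination; C6 is the only neighbour of C5 with hydrogen, so a single, conjugated alkene can form and the ring-fusion configuration of 5 is erased.

Step 5
Reactants: 6 Δ5-en-4-one
Product: 7 (1S,4S,10S)-1-methylbicyclo[5.3.0]dec-5-ene-4β,10β-diol (both hydroxyls cis to the C1 methyl)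
Conditions: (R)-1-methyl-3,3-diphenyltetrahydro-1H,3H-pyrrolo[1,2-c][1,3,2]oxazaborole [(R)-Me-CBS] (0.3 equiv), BH3·SMe2, THF, −30 °C; MeOH quench
Reagents that add atoms: none
Why: Corey–Bakshi–Shibata reduction; at C4 the alkylidene flank (C5) and at C10 the quaternary flank (C1) act as the large groups, so the (R)-oxazaborolidine should deliver hydride to the α face of both carbonyls; 1,2-reduction of the enone is faster than hydroboration of the hindered alkene at this temperature.

Step 6
Reactants: 7 4β,10β-diol
Product: 8 4β,10β-bis(tert-butyldimethylsilyloxy)-1β-methylbicyclo[5.3.0]dec-5-ene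
Conditions: TBSOTf, 2,6-lutidine, CH2Cl2, 0 °C
Reagents that add atoms: tert-butyldimethylsilyl trifluoromethanesulfonate, CC(C)(C)[Si](C)(C)OS(=O)(=O)C(F)(F)F
Why: Silylation with the silyl triflate reaches the neopentylic C10 hydroxyl as well as the allylic C4 hydroxyl; the ethers mask both carbinols against borane and place a bulky group on the β face next to C5.

Step 7
Reactants: 8 bis-silyl ether
Product: 10 4β,10β-bis(tert-butyldimethylsilyloxy)-1β-methyl-5α-H-bicyclo[5.3.0]decan-6α-ol, via 6α-alkylborane 9 (not isolated)
Conditions: BH3·THF, THF, 0 → 23 °C; then NaOH, H2O2, 0 °C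
Reagents that add atoms: borane–tetrahydrofuran (boron only in 9), B.C1CCOC1; hydrogen peroxide, OO
Why: Hydroboration–oxidation; boron goes to C6, the less substituted carbon and the one distal to the allylic oxygen, and syn addition from the α face (opposite to the axial C1 methyl and the 4β-silyloxy group, with only hydrogen in the α-axial position at C10) sets 5α-H and 6α-B together; oxidation replaces boron by hydroxyl with retention.

Step 8
Reactants: 10 6α-alcohol; 11 veratric acid (3,4-dimethoxybenzoic acid)
Product: 12 4β,10β-bis(tert-butyldimethylsilyloxy)-6α-(3,4-dimethoxybenzoyloxy)-1β-methyl-5α-H-bicyclo[5.3.0]decane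
Conditions: EDC·HCl, DMAP, CH2Cl2, 23 °C
Reagents that add atoms: none
Why: Steglich esterification of the only free hydroxyl, an equatorial secondary alcohol; no stereocentre is touched.

Step 9
Reactants: 12 bis-silyl veratrate
Product: 13 6α-(3,4-dimethoxybenzoyloxy)-1β-methyl-5α-H-bicyclo[5.3.0]decane-4β,10β-diol
Conditions: HF·pyridine, pyridine, THF, 0 → 23 °C
Reagents that add atoms: none
Why: Fluoride cleavage of both silyl ethers in a buffered acidic medium, which avoids the base-induced 1,3-acyl shift from O6 to O4 that tetrabutylammonium fluoride could cause.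

Step 10
Reactants: 13 diol veratrate
Product: 14 6α-(3,4-dimethoxybenzoyloxy)-1β-methyl-5α-H-bicyclo[5.3.0]decane-4,10-dione
Conditions: Dess–Martin periodinane, NaHCO3, CH2Cl2, 0 → 23 °C
Reagents that add atoms: none
Why: Dess–Martin oxidation of both secondary alcohols under neutral buffered conditions, chosen so that the β-aroyloxy ketone neither eliminates nor epimerises at C5.

Step 11
Reactants: 14 dione veratrate
Product: 15 4β-hydroxy-4α-isopropyl-6α-(3,4-dimethoxybenzoyloxy)-1β-methyl-5α-H-bicyclo[5.3.0]decan-10-one
Conditions: iPrMgCl, CeCl3, THF, −78 °C
Reagents that add atoms: isopropylmagnesium chloride, CC(C)[Mg]Cl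
Why: Organocerium 1,2-addition, which suppresses enolisation and β-hydride reduction; the C4 cyclopentanone reacts in preference to the C10 ketone flanked by quaternary C1 and to the aryl ester, and the reagent enters from the α face (next to axial H5 and opposite to the axial C1 methyl and the C5–C6 bond), giving the 4β-alcohol.

Step 12
Reactants: 15 saturated C10 ketone
Product: 16 4β-hydroxy-4α-isopropyl-6α-(3,4-dimethoxybenzoyloxy)-1β-methyl-5α-H-bicyclo[5.3.0]dec-8-en-10-one
Conditions: IBX (2-iodoxybenzoic acid, 1.3 equiv), DMSO/fluorobenzene, 65 °C
Reagents that add atoms: none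
Why: IBX-mediated α,β-dehydrogenation of a ketone; C9 is the only enolisable α-carbon, the tertiary alcohol and the ester are inert, and limiting the oxidant stops the reaction at the enone.

Step 13
Reactants: 16 Δ8-en-10-one
Product: 17 4β-hydroxy-4α-isopropyl-6α-(3,4-dimethoxybenzoyloxy)-1β,8-dimethyl-5α-H-bicyclo[5.3.0]decan-10-one (C8 epimers)
Conditions: Me2CuLi (from MeLi and CuI, 3 equiv), Et2O/THF, −78 → −40 °C; aq. NH4Cl
Reagents that add atoms: lithium dimethylcuprate, [Li+].C[Cu-]C
Why: Cuprate conjugate addition to a cis-disubstituted cycloheptenone; the ester is not attacked, one equivalent is consumed by the C4 hydroxyl, and the configuration at C8 is of no consequence because C8 becomes trigonal in step 14.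

Step 14
Reactants: 17 8-methyl ketone
Product: 18 4β-hydroxy-4α-isopropyl-6α-(3,4-dimethoxybenzoyloxy)-1β,8-dimethyl-5α-H-bicyclo[5.3.0]dec-8-en-10-one
Conditions: IBX (1.3 equiv), DMSO/fluorobenzene, 70 °C
Reagents that add atoms: none
Why: Second IBX dehydrogenation; enolisation is again possible only toward C9, so the C8=C9 bond returns with the methyl group on C8.

Step 15
Reactants: 18 8-methyl enone
Product: 19 4α-isopropyl-6α-(3,4-dimethoxybenzoyloxy)-1β,8-dimethyl-5α-H-bicyclo[5.3.0]dec-8-ene-4β,10β-diol
Conditions: NaBH4, CeCl3·7H2O, MeOH, −78 °C
Reagents that add atoms: none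
Why: Luche 1,2-reduction; hydride should attack the α face, antiperiplanar to the axial C1 methyl that stands perpendicular to the carbonyl plane (the sense known for angular-methyl hydrindanones, decalones and 17-keto steroids), giving the 10β-alcohol cis to the methyl.

Step 16
Reactants: 19 10β-allylic alcohol; 20 angelic acid ((Z)-2-methylbut-2-enoic acid)
Product: 21 (1S,4R,5S,6S,10R)-10α-angeloyloxy-4β-hydroxy-4α-isopropyl-6α-(3,4-dimethoxybenzoyloxy)-1β,8-dimethyl-5α-H-bicyclo[5.3.0]dec-8-ene (CNP0142353.1)
Conditions: PPh3, DIAD, toluene, 0 → 23 °C
Reagents that add atoms: none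
Why: Mitsunobu esterification with inversion; the carboxylate enters C10 from the α face, the open face that hydride used in step 15, while the oxyphosphonium group leaves from the β face; the medium is neutral, so the Z-enoate is not isomerised, and the tertiary C4 alcohol does not react.

## Compound list

1 | cycloheptane-1,3-dione | O=C1CCCCC(=O)C1 | starting material
2 | 2-methylcycloheptane-1,3-dione | CC1C(=O)CCCCC1=O | intermediate
3 | acrolein | C=CC=O | starting material
4 | 3-(1-methyl-2,7-dioxocycloheptyl)propanal | O=CCCC1(C)C(=O)CCCCC1=O | intermediate
5 | (3aR,8aS)-3a-hydroxy-8a-methyloctahydroazulene-3,8-dione (cis-fused ketol) | O=C1CCCC[C@@]2(O)[C@]1(C)CCC2=O | intermediate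
6 | (8aS)-8a-methyl-1,2,5,6,7,8a-hexahydroazulene-3,8-dione (Δ5-en-4-one, C10 ketone) | O=C1CCCC=C2[C@]1(C)CCC2=O | intermediate
7 | (1S,4S,10S)-1-methylbicyclo[5.3.0]dec-5-ene-4β,10β-diol | O[C@H]1CCCC=C2[C@]1(C)CC[C@@H]2O | intermediate
8 | 4β,10β-bis(TBS) ether of 7 | CC(C)(C)[Si](C)(C)O[C@H]1CCCC=C2[C@]1(C)CC[C@@H]2O[Si](C)(C)C(C)(C)C | intermediate
9 | 6α-alkylborane (BH2 on C6, 5α-H) | CC(C)(C)[Si](C)(C)O[C@H]1CCC[C@H](B)[C@@H]2[C@]1(C)CC[C@@H]2O[Si](C)(C)C(C)(C)C | intermediate
10 | 4β,10β-bis(TBSO)-5α-H-6α-ol | CC(C)(C)[Si](C)(C)O[C@H]1CCC[C@H](O)[C@@H]2[C@]1(C)CC[C@@H]2O[Si](C)(C)C(C)(C)C | intermediate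
11 | veratric acid | COc1ccc(C(=O)O)cc1OC | starting material
12 | 6α-veratrate of 10 | CC(C)(C)[Si](C)(C)O[C@H]1CCC[C@H](OC(=O)c3ccc(OC)c(OC)c3)[C@@H]2[C@]1(C)CC[C@@H]2O[Si](C)(C)C(C)(C)C | intermediate
13 | 6α-veratroyloxy-4β,10β-diol | O[C@H]1CCC[C@H](OC(=O)c3ccc(OC)c(OC)c3)[C@@H]2[C@]1(C)CC[C@@H]2O | intermediate
14 | 6α-veratroyloxy-5α-H-4,10-dione | O=C1CCC[C@H](OC(=O)c3ccc(OC)c(OC)c3)[C@@H]2[C@]1(C)CCC2=O | intermediate
15 | 4β-hydroxy-4α-isopropyl-6α-veratroyloxy-10-ketone | O=C1CCC[C@H](OC(=O)c3ccc(OC)c(OC)c3)[C@@H]2[C@]1(C)CC[C@@]2(O)C(C)C | intermediate
16 | Δ8-en-10-one | O=C1C=CC[C@H](OC(=O)c3ccc(OC)c(OC)c3)[C@@H]2[C@]1(C)CC[C@@]2(O)C(C)C | intermediate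
17 | 8-methyl-10-ketone (C8 epimers, centre left undefined) | O=C1CC(C)C[C@H](OC(=O)c3ccc(OC)c(OC)c3)[C@@H]2[C@]1(C)CC[C@@]2(O)C(C)C | intermediate
18 | 8-methyl-Δ8-en-10-one | O=C1C=C(C)C[C@H](OC(=O)c3ccc(OC)c(OC)c3)[C@@H]2[C@]1(C)CC[C@@]2(O)C(C)C | intermediate
19 | 8-methyl-Δ8-en-10β-ol | O[C@H]1C=C(C)C[C@H](OC(=O)c3ccc(OC)c(OC)c3)[C@@H]2[C@]1(C)CC[C@@]2(O)C(C)C | intermediate
20 | angelic acid | C/C=C(/C)C(=O)O | starting material
21 | CNP0142353.1, (1S,4R,5S,6S,10R) | C/C=C(/C)C(=O)O[C@@H]1C=C(C)C[C@H](OC(=O)c2ccc(OC)c(OC)c2)[C@@H]2[C@]1(C)CC[C@@]2(O)C(C)C | target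

## Step count and least certain steps

Total: 16 steps. Longest linear sequence: 16 steps, from cycloheptane-1,3-dione 1.

**Step 3 (key step).** The seven-membered diketone is more flexible than the six-membered one. Discrimination between the enantiotopic carbonyls may be weaker, the addition slower, and retro-benzoin equilibration or intermolecular aldehyde coupling may compete.
Fallback, from 4 back to 7: cyclise 4 with an achiral carbene (2-(pentafluorophenyl)-6,7-dihydro-5H-pyrrolo[2,1-c][1,2,4]triazol-2-ium tetrafluoroborate, DBU) to the racemic cis-fused ketol F1. Dehydrate it as in step 4 to the racemic enedione F2 and reduce this as in step 5. The oxazaborolidine fixes the absolute configuration of both new carbinol carbons, so the (S)-enantiomer gives 7 and the (R)-enantiomer gives the diastereomeric diol F3 (both hydroxyls trans to the methyl). The two are separated by chromatography and the route continues from 7.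

**Step 7.** Borane may attack from the methyl face, because ring A itself lies under the α face of the alkene, or it may add only sluggishly to an alkene flanked by two substituted carbons. Either would give the cis-fused 6β-alcohol or poor conversion.
Fallback, from 7 back to 10: epoxidise 7 with VO(acac)2 and tBuOOH, directed by the allylic 4β-hydroxyl, to the 5β,6β-epoxy diol F4. Silylate it (TBSOTf, 2,6-lutidine) to the epoxy bis-silyl ether F5. Treat F5 with BF3·OEt2 at −78 °C (Meinwald rearrangement): the C5–O bond ionises and the 6α-hydrogen migrates to the α face of C5, giving the trans-fused 6-ketone F6. Dissolving-metal reduction (Li, NH3, tBuOH, −78 °C) to the equatorial 6α-alcohol returns to 10.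

**Step 11.** The reagent may enolise the ketone toward C5, which would expel the veratrate or epimerise the ring fusion. It may also reduce the ketone by β-hydride transfer, or add to the C10 ketone or the ester.
Fallback, from 14 back to 15: add the less basic sp2 nucleophile isopropenylmagnesium bromide with CeCl3 at −78 °C to give the isopropenyl carbinol F7. Hydrogenate its 1,1-disubstituted alkene (H2, Pd/C, EtOAc) to reach 15.

**Step 16.** Displacement at a neopentylic allylic carbon may give way to elimination to a diene, allylic transposition, esterification with retention through an acyloxyphosphonium ion, or Z-to-E isomerisation of the angelate.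
Fallback, from 19 back to 21: invert first with the more acidic 4-nitrobenzoic acid (PPh3, DIAD, toluene, 60 °C) to the 10α-(4-nitrobenzoate) F8. Cleave it selectively beside the electron-rich veratrate (K2CO3, MeOH, 0 °C) to the 10α-alcohol F9. Acylate F9 with retention by Yamaguchi esterification: angelic acid 20, 2,4,6-trichlorobenzoyl chloride and Et3N give the mixed anhydride F10, which with DMAP in toluene gives 21. Should step 15 deliver F9 directly, the same acylation is used without inversion.

## Further compounds

F1 | step 3 | racemic cis-fused ketol | O=C1CCCCC2(O)C1(C)CCC2=O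
F2 | step 3 | racemic Δ5-ene-4,10-dione | O=C1CCCC=C2C1(C)CCC2=O
F3 | step 3 | diastereomeric diol from the (R)-enantiomer (both hydroxyls trans to the methyl) | O[C@H]1CCCC=C2[C@@]1(C)CC[C@@H]2O
F4 | step 7 | 5β,6β-epoxy-4β,10β-diol | O[C@H]1CCC[C@H]2O[C@@]23[C@]1(C)CC[C@@H]3O
F5 | step 7 | 5β,6β-epoxy-4β,10β-bis(TBS) ether | CC(C)(C)[Si](C)(C)O[C@H]1CCC[C@H]2O[C@@]23[C@]1(C)CC[C@@H]3O[Si](C)(C)C(C)(C)C
F6 | step 7 | 4β,10β-bis(TBSO)-5α-H-6-ketone | CC(C)(C)[Si](C)(C)O[C@H]1CCCC(=O)[C@@H]2[C@]1(C)CC[C@@H]2O[Si](C)(C)C(C)(C)C
F7 | step 11 | 4β-hydroxy-4α-isopropenyl-6α-veratroyloxy-10-ketone | O=C1CCC[C@H](OC(=O)c3ccc(OC)c(OC)c3)[C@@H]2[C@]1(C)CC[C@@]2(O)C(C)=C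
F8 | step 16 | 10α-(4-nitrobenzoate) | [O-][N+](=O)c4ccc(cc4)C(=O)O[C@@H]1C=C(C)C[C@H](OC(=O)c3ccc(OC)c(OC)c3)[C@@H]2[C@]1(C)CC[C@@]2(O)C(C)C
F9 | step 16 | 8-methyl-Δ8-en-10α-ol | O[C@@H]1C=C(C)C[C@H](OC(=O)c3ccc(OC)c(OC)c3)[C@@H]2[C@]1(C)CC[C@@]2(O)C(C)C
F10 | step 16 | angelic 2,4,6-trichlorobenzoic anhydride | C/C=C(/C)C(=O)OC(=O)c1c(Cl)cc(Cl)cc1Cl
A1 | alternative 1 | cycloheptene acid (C4 carboxyl on C5, vinyl on C1, C9=C10 alkene, 6-OTBS, 8-methyl) | OC(=O)[C@@H]1[C@@H](O[Si](C)(C)C(C)(C)C)C[C@@H](C)C=C[C@@]1(C)C=C
A2 | alternative 2 | bicyclic diene (10-OPMB, C5=C6 and C8=C9 alkenes, C4 dioxolane) | COc1ccc(CO[C@@H]2C=C(C)CC=C3[C@]2(C)CCC34OCCO4)cc1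
A3 | alternative 3 | hydroazulenone (C10 ketone, C6=C7 alkene, C8 methyl, O4 triethylsilyl ether) | O=C1C[C@@H](C)C=C[C@@H]2[C@]1(C)CC[C@@]2(O[Si](CC)(CC)CC)C(C)C
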